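The constants at 100 °C give the partner two exits: it decays by itself at 0.17 s⁻¹, and it meets starting material at 0.0424 s⁻¹ at the charged 0.80 M, so decay is the faster exit.

in all of them: starting material 0.80 M; partner 3.00 equiv; time 15 s

| charge | temperature |
|---|---|
| autumn | 120 °C |
| winter | 100 °C |

    starting material + partner → target (k1 = 0.053 M⁻¹ s⁻¹, Ea1 = 83.0 kJ mol⁻¹)
    starting material → side product A (k2 = 0.015 s⁻¹, Ea2 = 100 kJ mol⁻¹)
    2 starting material → side product B (k3 = 0.0044 M⁻¹ s⁻¹, Ea3 = 57.0 kJ mol⁻¹)
    partner → decomposed reagent (k4 = 0.17 s⁻¹, Ea4 = 86.0 kJ mol⁻¹)
    starting material + target → side product C (k5 = 0.078 M⁻¹ s⁻¹, Ea5 = 72.0 kJ mol⁻¹)
    (constants at 100 °C)

- percent here means starting material units held: one side product B or side product C counts as two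
- a doubled species enters its step squared and goes two at a time
- all constants are for 100 °C and move with temperature by the activation energies

1. the best flask by share of target in all that became target or side product A or side product B or side product C; "all alike" if 1.5 percentage points covers them all (autumn / winter / all alike)
2. share of target in all that became target or side product A or side product B or side product C, autumn
3. share of target in all that became target or side product A or side product B or side product C, winter

*What would you freeze?* I freeze c(starting material) at its charge. The partner then falls in a pseudo-first-order way, and the reciprocal of its total loss constant is 4.71 s in winter. I call this the partner window: the time in which c(partner) falls by a factor e, with c(starting material) held at its charge.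

*And in autumn?* From winter to autumn the decay speeds up by a factor of 4.1 and the target step by a factor of 3.9, so the autumn window is 1.16 s, shorter than winter's.

*But the hotter flask makes target faster. Why isn't that a gain?* With c(starting material) frozen, the share of partner that goes to target is the target step's pseudo-first-order constant times the window. That gives 20.0% in winter and 19.2% in autumn, a smaller share, because the decay gains more from the heat.

*So what do you count?* I count windows in the asked time: 3.19 in winter and 12.9 in autumn. As c(partner) fades, the target step fades with it, while starting material still has its routes to side products A, B and C, and one of those consumes target. So at the asked time the autumn flask has more windows behind it than the winter flask, and a longer stretch with c(partner) faded.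

*Your weak spot?* Freezing c(starting material) makes the window too short, since the real concentration falls. I commit to winter as the best flask, but not to a percentage. In winter the frozen window leaves 4.13% of the partner at the end.

The forecast, stepped by hand, names winter. It gives autumn 21.6% (20% to 23.2%) and winter 41.8% (40.3% to 43.3%), and says of autumn that “starting material keeps destroying target and forming A”.

The simulation gives winter as best, with 42.9% against 22.8% for autumn, both inside the forecast's ranges. Winter has not come to rest at 15 s: it holds 32% of its starting material and 5.6% of its partner, against the window's 4.13%, and target is made at 0.393 of the rate it is used up. Read at 40 s, or 8.49 windows, the winter flask gives 25.1%, still 2.3 percentage points above autumn at its 12.9 windows. At ten times the asked time, 150 s, the order turns: autumn stands at 18.5%, above winter at 16.0%.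

(All constants are invented, and the outcome is calculated.)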